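A direct plan would build the epoxy diene allylsilane A1 from geranyl acetate in about ten steps and close rings A and B by a Lewis-acid epoxy-polyene cyclisation to the bicyclic alcohol A2 (bonds C4–C5 and C9–C10).
It would then delete the C3 hydroxyl, make 8α-OH by epoxidation and hydride opening, carry oxygen to C6 through the ether A3 and a lactone, and finish the side chain by B-alkyl Suzuki coupling, Sharpless epoxidation, perhydrolysis and cross metathesis of the vinyl silyl peroxide A4.
Weak point 1, the radical deoxygenation at C3: the cyclisation would put oxygen where the target has none and none at C6, so two steps would only erase what the key step made.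
Weak point 2, the oxygen relay from C18 to C6 (hypoiodite C–H abstraction, RuO4 oxidation, lactone opening): five steps and two protecting-group changes would be spent on one hydroxyl, and three more on 8α-OH, with no new C–C bond.
Weak point 3, the run-up to the cyclisation: ten linear steps of acetate, benzyl, silyl and ester redox changes would precede the key step, so the longest linear sequence would pass thirty steps.

**Retrosynthetic overview**
The target comes from cross metathesis of butenolide 38 with vinyl silyl peroxide 30; C13–OOH comes from a Sharpless epoxide by perhydrolysis, and the side chain from a B-alkyl Suzuki coupling on a C9 vinyl group.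
Rings A and B close together in an intramolecular Diels–Alder reaction of the open-chain trienoate 18, which forms C3–C4 and C5–C10: the C18 ester on quaternary C4 next to C5–H is read as an (E)-2-methyl enoate dienophile, C10(CH3)=C1–C2=C3 as the diene, and C6–C9 as the tether.
The tether already carries ring B's 6α-O, 8α-O/8β-CH3 and the C9 handle, set on the chain by catalytic propargylation (C6) and by Shi epoxidation with anti opening (C8, C9); two Negishi carboalumination–vinylations make both (E)-trisubstituted alkenes.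
So there is no oxygen to delete at C3, no relay to C6, C18 is an ester from step 1, and after ring closure the core needs only hydrogenation of C1=C2.
Key step: step 10

Remark: labdane numbering (C1–C20, butenolide C2'–C5') is used throughout. In step 3 the (S)-acid is named on the premise that the known sense of induction with aryl and alkenyl aldehydes ((R)-acid gives the (R)-carbinol) extends to aldehyde 4. Aldehyde 1 is used as its commercial aqueous solution.

Step 1
Reactants: 1 2,2-dimethoxyacetaldehyde; 2 methyl 2-(triphenyl-λ5-phosphanylidene)propanoate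
Product: 3 methyl (2E)-4,4-dimethoxy-2-methylbut-2-enoate
Conditions: CH2Cl2, 0 °C to rt
Reagents that add atoms: none
Why: Wittig olefination with a stabilised α-methyl ylide should give the (E)-enoate (ester trans to the acetal carbon), which fixes the C4=C5 geometry that the cycloaddition later turns into the relative configuration of C4 and C5.

Step 2
Reactants: 3 methyl (2E)-4,4-dimethoxy-2-methylbut-2-enoate
Product: 4 methyl (2E)-2-methyl-4-oxobut-2-enoate
Conditions: Amberlyst-15, acetone/H2O, rt
Reagents that add atoms: water, O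
Why: Acid-catalysed acetal hydrolysis unmasks C6 as the aldehyde without touching the conjugated ester, and the E alkene is the stable isomer.

Step 3
Reactants: 4 methyl (2E)-2-methyl-4-oxobut-2-enoate; 5 allenylboronic acid pinacol ester
Product: 7 methyl (2E,4S)-4-hydroxy-2-methylhept-2-en-6-ynoate, via O-pinacolboryl ether 6 (not isolated)
Conditions: (S)-TRIP phosphoric acid (5 mol%), 4 Å MS, toluene, −20 °C; aq NaHCO3
Reagents that add atoms: none
Why: Brønsted-acid-catalysed propargylboration of an aldehyde: the allenyl boronate adds through a closed six-membered transition state with allylic transposition, so only the aldehyde reacts and only the homopropargylic alcohol forms, and the chiral phosphoric acid shields one face to set C6 as S.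

Step 4
Reactants: 7 methyl (2E,4S)-4-hydroxy-2-methylhept-2-en-6-ynoate
Product: 8 methyl (2E,4S)-4-(tert-butyldimethylsilyloxy)-2-methylhept-2-en-6-ynoate
Conditions: TBSCl, imidazole, DMF, rt
Reagents that add atoms: tert-butyldimethylsilyl chloride, CC(C)(C)[Si](C)(C)Cl
Why: Standard silylation; the bulky silyl ether later steers the dienophile through A(1,3) strain and keeps O6 from opening the epoxide of step 6.

Step 5
Reactants: 8 silyl ether alkyne; 9 vinyl bromide
Product: 11 methyl (2E,4S,6E)-4-(tert-butyldimethylsilyloxy)-2,6-dimethylnona-2,6,8-trienoate, via alkenyldimethylalane 10 (not isolated)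
Conditions: Me3Al, Cp2ZrCl2 (cat.), ClCH2CH2Cl, 0 °C to rt; then 9, Pd(PPh3)4 (cat.), ZnCl2, THF, rt
Reagents that add atoms: trimethylaluminium, C[Al](C)C (its CH3 becomes C17; the AlMe2 unit stays in 10 only)
Why: Negishi zirconium-catalysed carboalumination adds CH3 and Al syn with CH3 on the internal carbon C8, and the palladium-catalysed coupling of the alkenylalane with vinyl bromide goes with retention, which gives the (E)-trisubstituted C8=C9 alkene; the conjugated ester is slow towards Me3Al at this temperature.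

Step 6
Reactants: 11 diene ester
Product: 12 methyl (2E,4S)-4-(tert-butyldimethylsilyloxy)-5-[(2R,3R)-3-ethenyl-2-methyloxiran-2-yl]-2-methylpent-2-enoate
Conditions: D-fructose-derived Shi ketone (30 mol%), Oxone, K2CO3, Bu4NHSO4, MeCN/CH2(OMe)2/aq borate buffer (pH 10.5), 0 °C
Reagents that add atoms: potassium peroxymonosulfate (oxygen donor relayed by the dioxirane), [K+].[O-]S(=O)(=O)OO
Why: Shi asymmetric epoxidation: the chiral dioxirane attacks only the electron-rich trisubstituted alkene of the diene (not the vinyl end or the enoate) through the spiro transition state, which for (E)-alkenes delivers the (R,R)-epoxide, so C8 gets its oxygen on the later α face under reagent control.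

Step 7
Reactants: 12 vinyl epoxide; 13 (trimethylsilyl)acetylene
Product: 15 methyl (2E,4S,6R,7R)-4-(tert-butyldimethylsilyloxy)-7-ethynyl-6-hydroxy-2,6-dimethylnona-2,8-dienoate, via C-silyl alkyne 14 (not isolated)
Conditions: 13, n-BuLi, toluene, −78 °C; Et2AlCl, 0 °C; then 12, 0 °C; aq Rochelle salt; then K2CO3, MeOH, rt
Reagents that add atoms: none
Why: Alkynylalane opening of a vinyl epoxide: aluminium activates the oxirane and the alkynyl group attacks the allylic secondary carbon C9 from the side opposite to oxygen (SN2 with inversion), which leaves the tertiary C8–O bond untouched (8R, the later 8α-OH with 8β-CH3) and sets C9 as R (the later 9α-H), and methanolic carbonate then removes the C-silyl group.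

Step 8
Reactants: 15 enyne alcohol; 9 vinyl bromide
Product: 17 methyl (2E,4S,6R,7R,8E)-4-(tert-butyldimethylsilyloxy)-7-ethenyl-6-hydroxy-2,6,8-trimethylundeca-2,8,10-trienoate, via alkenylalane aluminium alkoxide 16 (not isolated)
Conditions: Me3Al (4 equiv), Cp2ZrCl2, ClCH2CH2Cl, 0 °C to rt; then 9, Pd(PPh3)4 (cat.), ZnCl2, THF, rt
Reagents that add atoms: trimethylaluminium, C[Al](C)C (its CH3 becomes C20; the aluminium units stay in 16 only)
Why: Second Negishi carboalumination and cross-coupling: syn methylalumination of the terminal alkyne, helped by the neighbouring aluminium alkoxide, puts the C20 methyl on C10 and the new vinyl group trans to C9, so the (E)-diene with C9 in the outside position results, while the monosubstituted C11=C12 alkene is much slower than the alkyne.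

Step 9
Reactants: 17 trienoate alcohol
Product: 18 methyl (2E,4S,6R,7R,8E)-4-(tert-butyldimethylsilyloxy)-7-ethenyl-2,6,8-trimethyl-6-(triethylsilyloxy)undeca-2,8,10-trienoate
Conditions: TESOTf, 2,6-lutidine, CH2Cl2, −78 to 0 °C
Reagents that add atoms: triethylsilyl triflate, CC[Si](CC)(CC)OS(=O)(=O)C(F)(F)F
Why: Silyl triflate silylation covers the hindered tertiary alcohol, which would otherwise capture C13 when the side-chain epoxide is opened in step 15.

Step 10
Reactants: 18 open-chain trienoate
Product: 19 methyl 6α-(tert-butyldimethylsilyloxy)-8α-(triethylsilyloxy)-13,14,15,16-tetranorlabda-1,11-dien-18-oate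
Conditions: toluene (0.01 M), BHT (cat.), 170 °C, sealed tube
Reagents that add atoms: none
Why: Thermal intramolecular Diels–Alder reaction of a 2,8,10-undecatrienoate, a concerted [4+2] cycloaddition in which the internal C5–C10 bond is the more advanced; the closest known reaction type is the cyclisation of terminally activated (E)-trienoates to trans-fused octalins. Ring A closes as the new cyclohexene (bonds C3–C4 and C5–C10) and ring B closes at the same time from the four-atom tether C6–C9, which folds as a chair. C4 follows from the E geometry of the dienophile (CO2Me cis to H5, hence ester α and CH3 β); C5 follows from C6, because A(1,3) strain with the C19 methyl holds H6 in the enoate plane and leaves the diene only the face that makes H5 α and the silyloxy group equatorial; C10 follows from the E diene (C9 outside, C20 inside) and the endo position of the ester, which places C20 β and gives the trans ring fusion. The silyloxy group at C8 and the vinyl group at C9 are equatorial in this same chair, so all three tether stereocentres favour one transition state, and the geminal substitution at C8 helps the fold. The step needs endo (trans-fused) over exo (cis-fused) selectivity and a cycloaddition faster than the 1,5-hydrogen shift of the inside methyl group of the diene; the ester orientation and the chair tether should secure the first and the activated dienophile the second, the cis-fused isomer being the expected by-product.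

Step 11
Reactants: 20 but-2-yn-1-ol
Product: 22 (E)-3-iodobut-2-en-1-ol, via alkenylzirconocene 21 (not isolated)
Conditions: Cp2Zr(H)Cl (2.2 equiv), THF, rt to 40 °C; I2, −78 to 0 °C; then H2O
Reagents that add atoms: iodine, [I][I]; Cp2Zr(H)Cl, [H-].[Cl-].[Zr+4].c1cc[cH-]c1.c1cc[cH-]c1 (zirconium units of 21 only)
Why: Syn hydrozirconation with excess Cp2Zr(H)Cl equilibrates zirconium to C3, remote from the zirconium alkoxide, and iodinolysis with retention gives the (E)-iodide.

Step 12
Reactants: 19 bicyclic diene; 22 (E)-3-iodobut-2-en-1-ol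
Product: 24 methyl (13E)-6α-(tert-butyldimethylsilyloxy)-15-hydroxy-8α-(triethylsilyloxy)labda-1,13-dien-18-oate, via B-alkyl-9-BBN adduct 23 (not isolated)
Conditions: 9-BBN-H, THF, rt; then 22, Pd(dppf)Cl2 (cat.), AsPh3 (cat.), aq K3PO4, DMF, rt
Reagents that add atoms: 9-BBN-H, [H]B1C2CCCC1CCC2 (boron unit of 23 only)
Why: 9-BBN adds only to the monosubstituted C11=C12 alkene (the 1,2-disubstituted ring alkene next to quaternary C10 is far slower), and the B-alkyl Suzuki–Miyaura coupling forms C12–C13 with retention of the iodide geometry to give the 13E alkene.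

Step 13
Reactants: 24 (13E)-allylic alcohol
Product: 25 methyl (13S,14S)-6α-(tert-butyldimethylsilyloxy)-13,14-epoxy-15-hydroxy-8α-(triethylsilyloxy)labd-1-en-18-oate
Conditions: Ti(O-i-Pr)4, L-(+)-diethyl tartrate, t-BuOOH, 4 Å MS, CH2Cl2, −20 °C
Reagents that add atoms: tert-butyl hydroperoxide, CC(C)(C)OO
Why: Sharpless asymmetric epoxidation acts only on the allylic alcohol (the ring alkene has no directing hydroxyl) and is reagent-controlled, L-(+)-tartrate converting this geraniol-type (E)-alcohol to the (13S,14S)-epoxide.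

Step 14
Reactants: 25 epoxy alcohol with ring alkene
Product: 26 methyl (13S,14S)-6α-(tert-butyldimethylsilyloxy)-13,14-epoxy-15-hydroxy-8α-(triethylsilyloxy)labdan-18-oate
Conditions: H2 (1 atm), Pd/C, NaHCO3, EtOAc, rt
Reagents that add atoms: none
Why: Heterogeneous catalytic hydrogenation removes the C1=C2 alkene left by the cycloaddition, the only C=C bond at this stage, under buffered neutral conditions that a trisubstituted epoxy alcohol and silyl ethers tolerate; no stereocentre is formed.

Step 15
Reactants: 26 epoxy alcohol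
Product: 27 methyl (13R,14S)-6α-(tert-butyldimethylsilyloxy)-13-hydroperoxy-14,15-dihydroxy-8α-(triethylsilyloxy)labdan-18-oate
Conditions: anhydrous H2O2 in Et2O (large excess), MoO2(acac)2 (cat.), 0 °C to rt
Reagents that add atoms: hydrogen peroxide, OO
Why: Molybdenum-catalysed perhydrolysis of an epoxide: hydrogen peroxide attacks the tertiary C13 from the side opposite to the epoxide oxygen, so inversion should give the (13R)-hydroperoxide, and the silylated O8 cannot compete as a nucleophile.

Step 16
Reactants: 27 hydroperoxy diol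
Product: 28 methyl (13R,14S)-6α-(tert-butyldimethylsilyloxy)-14,15-dihydroxy-8α-(triethylsilyloxy)-13-(triethylsilylperoxy)labdan-18-oate
Conditions: Et3SiCl (1.0 equiv), Et3N, CH2Cl2, −78 to −40 °C
Reagents that add atoms: chlorotriethylsilane, CC[Si](CC)(CC)Cl
Why: Chemoselective silylation: the hydroperoxide is more acidic than the alcohols and its anion is an α-effect nucleophile, so one equivalent of chlorosilane with triethylamine should cap it before the diol.

Step 17
Reactants: 28 silylperoxy diol
Product: 29 methyl (13R)-6α-(tert-butyldimethylsilyloxy)-14-oxo-8α-(triethylsilyloxy)-13-(triethylsilylperoxy)-15-norlabdan-18-oate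
Conditions: NaIO4 on silica gel, CH2Cl2, 0 °C to rt
Reagents that add atoms: none
Why: Malaprade glycol cleavage removes C15 as formaldehyde and leaves a non-enolisable α-peroxy aldehyde, and the supported reagent keeps bulk water from the silyl peroxide.

Step 18
Reactants: 29 α-silylperoxy aldehyde
Product: 30 methyl (13R)-6α-(tert-butyldimethylsilyloxy)-8α-(triethylsilyloxy)-13-(triethylsilylperoxy)labd-14-en-18-oate
Conditions: MePPh3Br, KHMDS, THF, −78 °C
Reagents that add atoms: methyltriphenylphosphonium bromide, C[P+](c1ccccc1)(c1ccccc1)c1ccccc1.[Br-]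
Why: Wittig methylenation of a non-enolisable aldehyde is fast at −78 °C, where the ylide should not attack the O–O bond, and the quaternary C13 cannot epimerise.

Step 19
Reactants: 31 methyl propiolate; 32 (E)-crotonaldehyde
Product: 34 racemic methyl (5E)-4-hydroxyhept-5-en-2-ynoate, via lithium methyl propiolate 33 (not isolated)
Conditions: 31, LDA, THF, −78 °C; then 32; AcOH quench at −78 °C
Reagents that add atoms: lithium diisopropylamide, [Li+].CC(C)[N-]C(C)C (lithium of 33 only)
Why: 1,2-Addition of the lithium acetylide of methyl propiolate to the enal at −78 °C gives the racemic carbinol.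

Step 20
Reactants: 34 racemic carbinol
Product: 35 methyl (5E)-4-oxohept-5-en-2-ynoate
Conditions: MnO2 (activated), CH2Cl2, rt
Reagents that add atoms: none
Why: Manganese dioxide oxidises the doubly activated (allylic, propargylic) alcohol under neutral conditions.

Step 21
Reactants: 35 enynone ester
Product: 36 methyl (4S,5E)-4-hydroxyhept-5-en-2-ynoate
Conditions: (S)-Alpine-Borane (from (−)-α-pinene and 9-BBN-H), neat, rt; then HOCH2CH2NH2, Et2O
Reagents that add atoms: none
Why: Midland reduction: the alkynyl group is the small substituent in the cyclic hydride-transfer transition state, and the reagent from (−)-α-pinene, which gives (S)-carbinols from alkyl alkynyl ketones, should set C5' as S.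

Step 22
Reactants: 36 (S)-hydroxy alkynoate
Product: 38 (5S)-4-methyl-5-[(E)-prop-1-enyl]furan-2(5H)-one, via open hydroxy enoate 37 (not isolated)
Conditions: Me2CuLi (from MeLi and CuI, 2.2 equiv), THF, −78 °C; aq NH4Cl at −78 °C, then rt
Reagents that add atoms: lithium dimethylcuprate, [Li+].C[Cu-]C
Why: Syn carbocupration of the alkynoate places the new methyl cis to hydrogen and the carbinol carbon cis to the ester, so the (Z)-hydroxy enoate lactonises on work-up without touching the C5'–O bond.

Step 23
Reactants: 30 vinyl silyl peroxide; 38 (S)-butenolide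
Product: 39 6-O-TBS-8-O-TES-13-OO-TES derivative of the target (14E)
Conditions: second-generation Hoveyda–Grubbs catalyst RuCl2(SIMes)(=CH-C6H4-2-O-i-Pr) (cat.), 38 (excess), CH2Cl2, 40 °C
Reagents that add atoms: none
Why: Olefin cross metathesis: the vinyl group on quaternary C13 does not homodimerise and the propenyl butenolide dimerises only slowly, so the cross product should dominate and form as the E alkene for steric reasons, and silyl peroxides are tolerated by ruthenium alkylidenes under neutral conditions.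

Step 24
Reactants: 39 tris-silyl derivative
Product: 40 CNP0128148.1
Conditions: HF·pyridine, pyridine, THF, 0 °C to rt
Reagents that add atoms: none
Why: Buffered fluoride-mediated desilylation removes the secondary TBS ether, the tertiary TES ether and the silyl peroxide under weakly acidic conditions that should neither epimerise C5' nor trigger Hock cleavage of the tertiary allylic hydroperoxide.

**Compound list**
1 | 2,2-dimethoxyacetaldehyde | COC(OC)C=O | starting material
2 | methyl 2-(triphenyl-λ5-phosphanylidene)propanoate | COC(=O)C(C)=P(c1ccccc1)(c1ccccc1)c1ccccc1 | starting material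
3 | methyl (2E)-4,4-dimethoxy-2-methylbut-2-enoate | COC(=O)/C(C)=C/C(OC)OC | intermediate
4 | methyl (2E)-2-methyl-4-oxobut-2-enoate | COC(=O)/C(C)=C/C=O | intermediate
5 | allenylboronic acid pinacol ester | C=C=CB1OC(C)(C)C(C)(C)O1 | starting material
6 | O-pinacolboryl ether of 7 (not isolated) | COC(=O)/C(C)=C/[C@@H](OB1OC(C)(C)C(C)(C)O1)CC#C | intermediate
7 | methyl (2E,4S)-4-hydroxy-2-methylhept-2-en-6-ynoate | COC(=O)/C(C)=C/[C@@H](O)CC#C | intermediate
8 | methyl (2E,4S)-4-(tert-butyldimethylsilyloxy)-2-methylhept-2-en-6-ynoate | COC(=O)/C(C)=C/[C@@H](O[Si](C)(C)C(C)(C)C)CC#C | intermediate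
9 | vinyl bromide | C=CBr | starting material
10 | (E)-alkenyldimethylalane from 8 (not isolated) | COC(=O)/C(C)=C/[C@@H](O[Si](C)(C)C(C)(C)C)C/C(C)=C/[Al](C)C | intermediate
11 | methyl (2E,4S,6E)-4-(tert-butyldimethylsilyloxy)-2,6-dimethylnona-2,6,8-trienoate | COC(=O)/C(C)=C/[C@@H](O[Si](C)(C)C(C)(C)C)C/C(C)=C/C=C | intermediate
12 | methyl (2E,4S)-4-(tert-butyldimethylsilyloxy)-5-[(2R,3R)-3-ethenyl-2-methyloxiran-2-yl]-2-methylpent-2-enoate | COC(=O)/C(C)=C/[C@@H](O[Si](C)(C)C(C)(C)C)C[C@@]1(C)O[C@@H]1C=C | intermediate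
13 | (trimethylsilyl)acetylene | C#C[Si](C)(C)C | starting material
14 | methyl (2E,4S,6R,7R)-4-(tert-butyldimethylsilyloxy)-6-hydroxy-2,6-dimethyl-7-[(trimethylsilyl)ethynyl]nona-2,8-dienoate (not isolated) | COC(=O)/C(C)=C/[C@@H](O[Si](C)(C)C(C)(C)C)C[C@@](C)(O)[C@H](C=C)C#C[Si](C)(C)C | intermediate
15 | methyl (2E,4S,6R,7R)-4-(tert-butyldimethylsilyloxy)-7-ethynyl-6-hydroxy-2,6-dimethylnona-2,8-dienoate | COC(=O)/C(C)=C/[C@@H](O[Si](C)(C)C(C)(C)C)C[C@@](C)(O)[C@H](C=C)C#C | intermediate
16 | (E)-alkenyldimethylalane O-dimethylaluminium alkoxide from 15 (not isolated) | COC(=O)/C(C)=C/[C@@H](O[Si](C)(C)C(C)(C)C)C[C@@](C)(O[Al](C)C)[C@H](C=C)/C(C)=C/[Al](C)C | intermediate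
17 | methyl (2E,4S,6R,7R,8E)-4-(tert-butyldimethylsilyloxy)-7-ethenyl-6-hydroxy-2,6,8-trimethylundeca-2,8,10-trienoate | COC(=O)/C(C)=C/[C@@H](O[Si](C)(C)C(C)(C)C)C[C@@](C)(O)[C@H](C=C)/C(C)=C/C=C | intermediate
18 | methyl (2E,4S,6R,7R,8E)-4-(tert-butyldimethylsilyloxy)-7-ethenyl-2,6,8-trimethyl-6-(triethylsilyloxy)undeca-2,8,10-trienoate | COC(=O)/C(C)=C/[C@@H](O[Si](C)(C)C(C)(C)C)C[C@@](C)(O[Si](CC)(CC)CC)[C@H](C=C)/C(C)=C/C=C | intermediate
19 | methyl 6α-(tert-butyldimethylsilyloxy)-8α-(triethylsilyloxy)-13,14,15,16-tetranorlabda-1,11-dien-18-oate | COC(=O)[C@]1(C)CC=C[C@@]2(C)[C@H]1[C@@H](O[Si](C)(C)C(C)(C)C)C[C@@](C)(O[Si](CC)(CC)CC)[C@@H]2C=C | intermediate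
20 | but-2-yn-1-ol | CC#CCO | starting material
21 | (E)-alkenylzirconocene zirconium alkoxide (not isolated) | C/[C-]=C\C[O-].[Zr+4].[Zr+4].[Cl-].[Cl-].c1cc[cH-]c1.c1cc[cH-]c1.c1cc[cH-]c1.c1cc[cH-]c1 | intermediate
22 | (E)-3-iodobut-2-en-1-ol | C/C(I)=C\CO | intermediate
23 | 12-(9-borabicyclo[3.3.1]nonan-9-yl) adduct of 19 (not isolated) | COC(=O)[C@]1(C)CC=C[C@@]2(C)[C@H]1[C@@H](O[Si](C)(C)C(C)(C)C)C[C@@](C)(O[Si](CC)(CC)CC)[C@@H]2CCB1C2CCCC1CCC2 | intermediate
24 | methyl (13E)-6α-(tert-butyldimethylsilyloxy)-15-hydroxy-8α-(triethylsilyloxy)labda-1,13-dien-18-oate | COC(=O)[C@]1(C)CC=C[C@@]2(C)[C@H]1[C@@H](O[Si](C)(C)C(C)(C)C)C[C@@](C)(O[Si](CC)(CC)CC)[C@@H]2CC/C(C)=C/CO | intermediate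
25 | methyl (13S,14S)-6α-(tert-butyldimethylsilyloxy)-13,14-epoxy-15-hydroxy-8α-(triethylsilyloxy)labd-1-en-18-oate | COC(=O)[C@]1(C)CC=C[C@@]2(C)[C@H]1[C@@H](O[Si](C)(C)C(C)(C)C)C[C@@](C)(O[Si](CC)(CC)CC)[C@@H]2CC[C@]3(C)O[C@H]3CO | intermediate
26 | methyl (13S,14S)-6α-(tert-butyldimethylsilyloxy)-13,14-epoxy-15-hydroxy-8α-(triethylsilyloxy)labdan-18-oate | COC(=O)[C@]1(C)CCC[C@@]2(C)[C@H]1[C@@H](O[Si](C)(C)C(C)(C)C)C[C@@](C)(O[Si](CC)(CC)CC)[C@@H]2CC[C@]3(C)O[C@H]3CO | intermediate
27 | methyl (13R,14S)-6α-(tert-butyldimethylsilyloxy)-13-hydroperoxy-14,15-dihydroxy-8α-(triethylsilyloxy)labdan-18-oate | COC(=O)[C@]1(C)CCC[C@@]2(C)[C@H]1[C@@H](O[Si](C)(C)C(C)(C)C)C[C@@](C)(O[Si](CC)(CC)CC)[C@@H]2CC[C@](C)([C@@H](O)CO)OO | intermediate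
28 | methyl (13R,14S)-6α-(tert-butyldimethylsilyloxy)-14,15-dihydroxy-8α-(triethylsilyloxy)-13-(triethylsilylperoxy)labdan-18-oate | COC(=O)[C@]1(C)CCC[C@@]2(C)[C@H]1[C@@H](O[Si](C)(C)C(C)(C)C)C[C@@](C)(O[Si](CC)(CC)CC)[C@@H]2CC[C@](C)([C@@H](O)CO)OO[Si](CC)(CC)CC | intermediate
29 | methyl (13R)-6α-(tert-butyldimethylsilyloxy)-14-oxo-8α-(triethylsilyloxy)-13-(triethylsilylperoxy)-15-norlabdan-18-oate | COC(=O)[C@]1(C)CCC[C@@]2(C)[C@H]1[C@@H](O[Si](C)(C)C(C)(C)C)C[C@@](C)(O[Si](CC)(CC)CC)[C@@H]2CC[C@](C)(C=O)OO[Si](CC)(CC)CC | intermediate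
30 | methyl (13R)-6α-(tert-butyldimethylsilyloxy)-8α-(triethylsilyloxy)-13-(triethylsilylperoxy)labd-14-en-18-oate | COC(=O)[C@]1(C)CCC[C@@]2(C)[C@H]1[C@@H](O[Si](C)(C)C(C)(C)C)C[C@@](C)(O[Si](CC)(CC)CC)[C@@H]2CC[C@](C)(C=C)OO[Si](CC)(CC)CC | intermediate
31 | methyl propiolate | C#CC(=O)OC | starting material
32 | (E)-crotonaldehyde | C/C=C/C=O | starting material
33 | lithium methyl propiolate (not isolated) | [Li+].[C-]#CC(=O)OC | intermediate
34 | racemic methyl (5E)-4-hydroxyhept-5-en-2-ynoate | C/C=C/C(O)C#CC(=O)OC | intermediate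
35 | methyl (5E)-4-oxohept-5-en-2-ynoate | C/C=C/C(=O)C#CC(=O)OC | intermediate
36 | methyl (4S,5E)-4-hydroxyhept-5-en-2-ynoate | C/C=C/[C@H](O)C#CC(=O)OC | intermediate
37 | methyl (2Z,4S,5E)-4-hydroxy-3-methylhepta-2,5-dienoate (not isolated) | C/C=C/[C@H](O)/C(C)=C\C(=O)OC | intermediate
38 | (5S)-4-methyl-5-[(E)-prop-1-enyl]furan-2(5H)-one | C/C=C/[C@@H]1OC(=O)C=C1C | intermediate
39 | 6-O-(tert-butyldimethylsilyl)-8-O-(triethylsilyl)-13-OO-(triethylsilyl) derivative of the target | COC(=O)[C@]1(C)CCC[C@@]2(C)[C@H]1[C@@H](O[Si](C)(C)C(C)(C)C)C[C@@](C)(O[Si](CC)(CC)CC)[C@@H]2CC[C@](C)(/C=C/[C@@H]3OC(=O)C=C3C)OO[Si](CC)(CC)CC | intermediate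
40 | CNP0128148.1 | COC(=O)[C@]1(C)CCC[C@@]2(C)[C@H]1[C@@H](O)C[C@@](C)(O)[C@@H]2CC[C@](C)(/C=C/[C@@H]1OC(=O)C=C1C)OO | target

Total step count: 24. Longest linear sequence: 19 steps (steps 1–10, 12–18, 23 and 24).

**Steps most likely to fail**

Step 10 (intramolecular Diels–Alder). The exo transition state may compete, so that much cis-fused decalin forms, or the cycloaddition may be slower than decomposition or hydrogen shift of the diene. The fallback changes the activating group to an aldehyde so that ring closure can run under Lewis-acid control at low temperature. It sets out from 18: i-Bu2AlH (CH2Cl2, −78 °C) would give (2E,4S,6R,7R,8E)-4-(tert-butyldimethylsilyloxy)-7-ethenyl-2,6,8-trimethyl-6-(triethylsilyloxy)undeca-2,8,10-trien-1-ol F1, and MnO2 the corresponding trienal F2. Me2AlCl (CH2Cl2, −78 to −20 °C) should then close both rings through the same chair, now with the aldehyde endo, to 6α-(tert-butyldimethylsilyloxy)-8α-(triethylsilyloxy)-13,14,15,16-tetranorlabda-1,11-dien-18-al F3. Pinnick oxidation (NaClO2, NaH2PO4, 2-methylbut-2-ene) to the 18-oic acid F4 and Me3SiCHN2 in MeOH/toluene would come back to the route at 19.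

Step 7 (alkynylalane opening of the vinyl epoxide). Attack may occur at the tertiary carbon C8 or in the SN2' sense at the vinyl terminus, or the Lewis acid may rearrange the epoxide. The fallback sets C8 and C9 by carbonyl allylation instead of epoxide opening and sets out from 8. Gold-catalysed hydration of the alkyne (Ph3PAuNTf2, MeOH/H2O, rt) would give methyl (2E,4S)-4-(tert-butyldimethylsilyloxy)-2-methyl-6-oxohept-2-enoate F5, kept neutral because of its β-silyloxy group. Allylboration with diisopropyl [(2E)-5-(trimethylsilyl)pent-2-en-4-yn-1-yl]boronate F6, in the presence of the enantiomer of 3,3'-dibromo-1,1'-bi-2-naphthol that delivers the 8R carbinol, should pass through a chair transition state with the chain CH2 and the alkynyl group equatorial. After hydrolysis of the borate this gives the same 8R,9R relationship and comes back to the route at 14, which is desilylated to 15 as in step 7.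

Step 23 (cross metathesis). Turnover at the vinyl group on quaternary C13 may be slow, the propenyl double bond of 38 may migrate, or C5' may epimerise. The fallback replaces methylenation and metathesis by a Julia–Kocienski olefination of aldehyde 29 with an open-chain, silyl-protected form of the butenolide; it sets out from 29 and, for the sulfone, from 36.
- TBSCl/imidazole on 36 would give methyl (4S,5E)-4-(tert-butyldimethylsilyloxy)hept-5-en-2-ynoate F7.
- Ozonolysis of the propenyl group with NaBH4 work-up would give methyl (4R)-4-(tert-butyldimethylsilyloxy)-5-hydroxypent-2-ynoate F8.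
- Mitsunobu reaction with 1-phenyl-1H-tetrazole-5-thiol would give methyl (4R)-4-(tert-butyldimethylsilyloxy)-5-[(1-phenyl-1H-tetrazol-5-yl)sulfanyl]pent-2-ynoate F9.
- Me2CuLi would give methyl (2Z,4R)-4-(tert-butyldimethylsilyloxy)-3-methyl-5-[(1-phenyl-1H-tetrazol-5-yl)sulfanyl]pent-2-enoate F10, which cannot lactonise because O5' is silylated.
- (NH4)6Mo7O24/H2O2 would give methyl (2Z,4R)-4-(tert-butyldimethylsilyloxy)-3-methyl-5-[(1-phenyl-1H-tetrazol-5-yl)sulfonyl]pent-2-enoate F11.
- KHMDS (DME, −60 °C) with 29 and F11 should give the (14E)-alkene, the 6,5'-bis-O-TBS-8-O-TES-13-OO-TES open-chain methyl ester F12.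
The fluoride treatment of step 24 would then remove the four silyl groups and let the (Z)-γ-hydroxy ester close the lactone, which comes back to the route at 40.

**Further compounds**
F1 | step 10 | (2E,4S,6R,7R,8E)-4-(tert-butyldimethylsilyloxy)-7-ethenyl-2,6,8-trimethyl-6-(triethylsilyloxy)undeca-2,8,10-trien-1-ol | OC/C(C)=C/[C@@H](O[Si](C)(C)C(C)(C)C)C[C@@](C)(O[Si](CC)(CC)CC)[C@H](C=C)/C(C)=C/C=C
F2 | step 10 | (2E,4S,6R,7R,8E)-4-(tert-butyldimethylsilyloxy)-7-ethenyl-2,6,8-trimethyl-6-(triethylsilyloxy)undeca-2,8,10-trienal | O=C/C(C)=C/[C@@H](O[Si](C)(C)C(C)(C)C)C[C@@](C)(O[Si](CC)(CC)CC)[C@H](C=C)/C(C)=C/C=C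
F3 | step 10 | 6α-(tert-butyldimethylsilyloxy)-8α-(triethylsilyloxy)-13,14,15,16-tetranorlabda-1,11-dien-18-al | O=C[C@]1(C)CC=C[C@@]2(C)[C@H]1[C@@H](O[Si](C)(C)C(C)(C)C)C[C@@](C)(O[Si](CC)(CC)CC)[C@@H]2C=C
F4 | step 10 | 6α-(tert-butyldimethylsilyloxy)-8α-(triethylsilyloxy)-13,14,15,16-tetranorlabda-1,11-dien-18-oic acid | OC(=O)[C@]1(C)CC=C[C@@]2(C)[C@H]1[C@@H](O[Si](C)(C)C(C)(C)C)C[C@@](C)(O[Si](CC)(CC)CC)[C@@H]2C=C
F5 | step 7 | methyl (2E,4S)-4-(tert-butyldimethylsilyloxy)-2-methyl-6-oxohept-2-enoate | COC(=O)/C(C)=C/[C@@H](O[Si](C)(C)C(C)(C)C)CC(C)=O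
F6 | step 7 | diisopropyl [(2E)-5-(trimethylsilyl)pent-2-en-4-yn-1-yl]boronate | CC(C)OB(C/C=C/C#C[Si](C)(C)C)OC(C)C
F7 | step 23 | methyl (4S,5E)-4-(tert-butyldimethylsilyloxy)hept-5-en-2-ynoate | C/C=C/[C@H](O[Si](C)(C)C(C)(C)C)C#CC(=O)OC
F8 | step 23 | methyl (4R)-4-(tert-butyldimethylsilyloxy)-5-hydroxypent-2-ynoate | OC[C@H](O[Si](C)(C)C(C)(C)C)C#CC(=O)OC
F9 | step 23 | methyl (4R)-4-(tert-butyldimethylsilyloxy)-5-[(1-phenyl-1H-tetrazol-5-yl)sulfanyl]pent-2-ynoate | c1ccccc1-n1nnnc1SC[C@H](O[Si](C)(C)C(C)(C)C)C#CC(=O)OC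
F10 | step 23 | methyl (2Z,4R)-4-(tert-butyldimethylsilyloxy)-3-methyl-5-[(1-phenyl-1H-tetrazol-5-yl)sulfanyl]pent-2-enoate | c1ccccc1-n1nnnc1SC[C@H](O[Si](C)(C)C(C)(C)C)/C(C)=C\C(=O)OC
F11 | step 23 | methyl (2Z,4R)-4-(tert-butyldimethylsilyloxy)-3-methyl-5-[(1-phenyl-1H-tetrazol-5-yl)sulfonyl]pent-2-enoate | c1ccccc1-n1nnnc1S(=O)(=O)C[C@H](O[Si](C)(C)C(C)(C)C)/C(C)=C\C(=O)OC
F12 | step 23 | (14E)-6,5'-bis-O-TBS-8-O-TES-13-OO-TES open-chain (2'Z)-methyl ester precursor of the target | COC(=O)[C@]1(C)CCC[C@@]2(C)[C@H]1[C@@H](O[Si](C)(C)C(C)(C)C)C[C@@](C)(O[Si](CC)(CC)CC)[C@@H]2CC[C@](C)(/C=C/[C@H](O[Si](C)(C)C(C)(C)C)/C(C)=C\C(=O)OC)OO[Si](CC)(CC)CC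
A1 | direct plan | (2Z,6E)-epoxy diene allylsilane tert-butyldimethylsilyl ether (cyclisation precursor) | c1ccccc1COC[C@]1(C)O[C@H]1CC/C(C)=C/CC/C(C[Si](C)(C)C)=C/CO[Si](C)(C)C(C)(C)C
A2 | direct plan | 18-benzyloxy-11-(tert-butyldimethylsilyloxy)-12,13,14,15,16-pentanorlabd-8(17)-en-3β-ol | c1ccccc1COC[C@]1(C)[C@@H](O)CC[C@@]2(C)[C@H]1CCC(=C)[C@@H]2CO[Si](C)(C)C(C)(C)C
A3 | direct plan | 6α,18-epoxy-11-(tert-butyldimethylsilyloxy)-8α-(triethylsilyloxy)-12,13,14,15,16-pentanorlabdane | C3[C@]1(C)CCC[C@@]2(C)[C@H]1[C@@H](O3)C[C@@](C)(O[Si](CC)(CC)CC)[C@@H]2CO[Si](C)(C)C(C)(C)C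
A4 | direct plan | methyl (13R)-6α,8α-bis(triethylsilyloxy)-13-(triethylsilylperoxy)labd-14-en-18-oate | COC(=O)[C@]1(C)CCC[C@@]2(C)[C@H]1[C@@H](O[Si](CC)(CC)CC)C[C@@](C)(O[Si](CC)(CC)CC)[C@@H]2CC[C@](C)(C=C)OO[Si](CC)(CC)CC
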